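The ester joining O–C4 of ring A (the benzoic acid ring) to carbonyl C7 of ring B (the middle ring) is traced back to a C4–C7 diaryl ketone. A Baeyer–Villiger oxidation then forms the C7–O and O–C4 bonds in one operation. It exploits that C4 of ring A sits between the ether oxygens on C3 and C5, which make ring A migrate in preference to ring B. The precursor is a fully benzylated triaryl ketone that already carries the ester to ring C (the terminal galloyl ring). Because the ring A carboxyl is also a benzyl ester, one hydrogenolysis completes the synthesis.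

Key step: step 7

Remarks on the chemistry (assumptions):
- Ring A numbering: C1 bears the carboxyl, C4 the ester oxygen. Ring B: C1 bears carbonyl carbon C7, C4 the oxygen acylated by ring C.
- The ring A carboxyl is carried as a benzyl ester, not an acid-labile ester. It is made in the same alkylation as the ethers, is inert to the acid-promoted peracid step, and leaves with the ethers in the last step.
- Ring C is attached to the ring B aldehyde before the C–C coupling, so no temporary protecting group on O4 of ring B is needed.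
- 3,4,5-Tris(benzyloxy)benzoic acid 6 is taken as a purchased material.
- The target has no stereocentre. Carbinol 10 and adduct 12 are racemic, and their stereocentre disappears on the way.

Step 1
Reactants: 1 4-bromo-3,5-dihydroxybenzoic acid
Product: 2 benzyl 3,5-bis(benzyloxy)-4-bromobenzoate
Conditions: BnBr (3.5 equiv), K2CO3, DMF, 60 °C
Reagents that add atoms: benzyl bromide, BrCc1ccccc1
Why: Williamson O-alkylation of both phenoxides and SN2 alkylation of the carboxylate should install all three benzyl groups in one operation, the aryl bromide being inert to carbonate base.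

Step 2
Reactants: 3 3,4,5-trihydroxybenzaldehyde
Product: 4 3,4,5-tris(benzyloxy)benzaldehyde
Conditions: BnBr (3.5 equiv), K2CO3, cat. KI, DMF, 60 °C, N2
Reagents that add atoms: benzyl bromide, BrCc1ccccc1
Why: Williamson ether synthesis on the three phenols under exclusion of air, which protects the base-sensitive pyrogallol unit from oxidation, should give the tribenzyl ether.

Step 3
Reactants: 4 3,4,5-tris(benzyloxy)benzaldehyde
Product: 5 3,5-bis(benzyloxy)-4-hydroxybenzaldehyde
Conditions: MgBr2·OEt2 (2 equiv), toluene/Et2O, 80 °C; then 1 M HCl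
Reagents that add atoms: none
Why: Lewis-acid-mediated regioselective ether cleavage should remove only the central C4 benzyl group, because that ether is twisted out of the ring plane by its two neighbours, is chelated by MgBr2 together with O3, and leaves as the phenoxide conjugated to the para formyl group while bromide takes the benzyl carbon by SN2.

Step 4
Reactants: 6 3,4,5-tris(benzyloxy)benzoic acid; 5 3,5-bis(benzyloxy)-4-hydroxybenzaldehyde
Product: 8 2,6-bis(benzyloxy)-4-formylphenyl 3,4,5-tris(benzyloxy)benzoate, via 3,4,5-tris(benzyloxy)benzoyl chloride 7 (not isolated)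
Conditions: (COCl)2, cat. DMF, CH2Cl2, 0 °C to rt, concentrate; then 5, Et3N, cat. DMAP, CH2Cl2, 0 °C to rt
Reagents that add atoms: none
Why: Acid chloride formation followed by DMAP-catalysed O-acylation should succeed on this flanked phenol because the para formyl group makes it acidic and the acylpyridinium ion is small and highly electrophilic.

Step 5
Reactants: 2 benzyl 3,5-bis(benzyloxy)-4-bromobenzoate; 8 2,6-bis(benzyloxy)-4-formylphenyl 3,4,5-tris(benzyloxy)benzoate
Product: 10 benzyl 3,5-bis(benzyloxy)-4-[{3,5-bis(benzyloxy)-4-[3,4,5-tris(benzyloxy)benzoyloxy]phenyl}(hydroxy)methyl]benzoate (racemic), via arylmagnesium chloride 9 (not isolated)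
Conditions: 2 (1.2 equiv), iPrMgCl·LiCl (1.15 equiv), THF, −20 °C; then 8 (1.0 equiv), THF, −40 to −20 °C; aq NH4Cl
Reagents that add atoms: none
Why: Bromine–magnesium exchange (Knochel type), accelerated by the two ortho ether oxygens and the para ester, should give a hindered arylmagnesium chloride that undergoes Grignard 1,2-addition to the aldehyde far faster than it attacks either ester at low temperature; the carbinol stereocentre forms without control and is erased in step 6.

Step 6
Reactants: 10 benzyl 3,5-bis(benzyloxy)-4-[{3,5-bis(benzyloxy)-4-[3,4,5-tris(benzyloxy)benzoyloxy]phenyl}(hydroxy)methyl]benzoate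
Product: 11 benzyl 3,5-bis(benzyloxy)-4-{3,5-bis(benzyloxy)-4-[3,4,5-tris(benzyloxy)benzoyloxy]benzoyl}benzoate
Conditions: Dess–Martin periodinane (1.5 equiv), CH2Cl2, rt; aq Na2S2O3/NaHCO3 work-up
Reagents that add atoms: none
Why: Dess–Martin oxidation of a secondary diaryl carbinol to the ketone is mild and near neutral, so benzyl ethers and both esters should remain untouched.

Step 7
Reactants: 11 benzyl 3,5-bis(benzyloxy)-4-{3,5-bis(benzyloxy)-4-[3,4,5-tris(benzyloxy)benzoyloxy]benzoyl}benzoate
Product: 13 benzyl 3,5-bis(benzyloxy)-4-{3,5-bis(benzyloxy)-4-[3,4,5-tris(benzyloxy)benzoyloxy]benzoyloxy}benzoate, via Criegee adduct 12 (not isolated)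
Conditions: mCPBA (3 equiv), CF3CO2H (2 equiv), CH2Cl2, 0 °C to rt, dark; aq Na2S2O3/NaHCO3 work-up
Reagents that add atoms: 3-chloroperoxybenzoic acid (mCPBA), O=C(OO)c1cccc(Cl)c1
Why: Baeyer–Villiger oxidation: the peracid, helped by CF3CO2H protonating the carbonyl, adds to C7 to give Criegee adduct 12, and the aryl group antiperiplanar to the O–O bond shifts from C7 to the proximal peroxide oxygen as 3-chlorobenzoate leaves, which creates the C7–O and O–C4 bonds of the ring A/ring B ester. The closest known reaction type is the peracid oxidation of alkoxy-substituted benzophenones and 2,6-dialkoxyaryl ketones to aryl esters. No ring is closed and no stereocentre is formed, so the only selectivity needed is which aryl group migrates. Ring A is expected to migrate because its ipso carbon C4 carries ether oxygens on both neighbouring carbons C3 and C5, whose lone pairs stabilise the positive charge building up in the bridged transition state, and because the two ortho substituents twist ring A out of conjugation with the carbonyl; this should outweigh the para benzyl ester, whereas C1 of ring B has only a weakly donating para acyloxy group and two inductively withdrawing meta ethers. Benzyl ethers, the benzyl ester and the aryl ester to ring C are inert to mCPBA with a little CF3CO2H, and the acyl substituents on all three rings slow electrophilic ring hydroxylation.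

Step 8
Reactants: 13 benzyl 3,5-bis(benzyloxy)-4-{3,5-bis(benzyloxy)-4-[3,4,5-tris(benzyloxy)benzoyloxy]benzoyloxy}benzoate
Product: 14 3,5-dihydroxy-4-{3,5-dihydroxy-4-[(3,4,5-trihydroxybenzoyl)oxy]benzoyloxy}benzoic acid (CNP0121783.0)
Conditions: H2 (1 atm), 10% Pd/C, THF, rt; filter, concentrate below 30 °C
Reagents that add atoms: none
Why: Catalytic hydrogenolysis should cleave the seven benzyl ethers and the benzyl ester while leaving the two aryl ester bonds intact, and the neutral aprotic medium avoids transesterification and migration of the 4-O-acyl groups to the neighbouring free phenols.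

Compound list
1 | 4-bromo-3,5-dihydroxybenzoic acid | O=C(O)c1cc(O)c(Br)c(O)c1 | starting material
2 | benzyl 3,5-bis(benzyloxy)-4-bromobenzoate | O=C(OCc1ccccc1)c1cc(OCc2ccccc2)c(Br)c(OCc2ccccc2)c1 | intermediate
3 | 3,4,5-trihydroxybenzaldehyde | O=Cc1cc(O)c(O)c(O)c1 | starting material
4 | 3,4,5-tris(benzyloxy)benzaldehyde | O=Cc1cc(OCc2ccccc2)c(OCc2ccccc2)c(OCc2ccccc2)c1 | intermediate
5 | 3,5-bis(benzyloxy)-4-hydroxybenzaldehyde | O=Cc1cc(OCc2ccccc2)c(O)c(OCc2ccccc2)c1 | intermediate
6 | 3,4,5-tris(benzyloxy)benzoic acid | O=C(O)c1cc(OCc2ccccc2)c(OCc2ccccc2)c(OCc2ccccc2)c1 | starting material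
7 | 3,4,5-tris(benzyloxy)benzoyl chloride (not isolated) | O=C(Cl)c1cc(OCc2ccccc2)c(OCc2ccccc2)c(OCc2ccccc2)c1 | intermediate
8 | 2,6-bis(benzyloxy)-4-formylphenyl 3,4,5-tris(benzyloxy)benzoate | O=Cc1cc(OCc2ccccc2)c(OC(=O)c2cc(OCc3ccccc3)c(OCc3ccccc3)c(OCc3ccccc3)c2)c(OCc2ccccc2)c1 | intermediate
9 | [2,6-bis(benzyloxy)-4-(benzyloxycarbonyl)phenyl]magnesium chloride, as its LiCl complex (not isolated) | O=C(OCc1ccccc1)c1cc(OCc2ccccc2)c([Mg]Cl)c(OCc2ccccc2)c1 | intermediate
10 | benzyl 3,5-bis(benzyloxy)-4-[{3,5-bis(benzyloxy)-4-[3,4,5-tris(benzyloxy)benzoyloxy]phenyl}(hydroxy)methyl]benzoate, racemic | O=C(OCc1ccccc1)c1cc(OCc2ccccc2)c(C(O)c2cc(OCc3ccccc3)c(OC(=O)c3cc(OCc4ccccc4)c(OCc4ccccc4)c(OCc4ccccc4)c3)c(OCc3ccccc3)c2)c(OCc2ccccc2)c1 | intermediate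
11 | benzyl 3,5-bis(benzyloxy)-4-{3,5-bis(benzyloxy)-4-[3,4,5-tris(benzyloxy)benzoyloxy]benzoyl}benzoate | O=C(OCc1ccccc1)c1cc(OCc2ccccc2)c(C(=O)c2cc(OCc3ccccc3)c(OC(=O)c3cc(OCc4ccccc4)c(OCc4ccccc4)c(OCc4ccccc4)c3)c(OCc3ccccc3)c2)c(OCc2ccccc2)c1 | intermediate
12 | Criegee adduct: benzyl 3,5-bis(benzyloxy)-4-[{3,5-bis(benzyloxy)-4-[3,4,5-tris(benzyloxy)benzoyloxy]phenyl}(3-chlorobenzoylperoxy)(hydroxy)methyl]benzoate, racemic (not isolated) | O=C(OCc1ccccc1)c1cc(OCc2ccccc2)c(C(O)(OOC(=O)c2cccc(Cl)c2)c2cc(OCc3ccccc3)c(OC(=O)c3cc(OCc4ccccc4)c(OCc4ccccc4)c(OCc4ccccc4)c3)c(OCc3ccccc3)c2)c(OCc2ccccc2)c1 | intermediate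
13 | benzyl 3,5-bis(benzyloxy)-4-{3,5-bis(benzyloxy)-4-[3,4,5-tris(benzyloxy)benzoyloxy]benzoyloxy}benzoate | O=C(OCc1ccccc1)c1cc(OCc2ccccc2)c(OC(=O)c2cc(OCc3ccccc3)c(OC(=O)c3cc(OCc4ccccc4)c(OCc4ccccc4)c(OCc4ccccc4)c3)c(OCc3ccccc3)c2)c(OCc2ccccc2)c1 | intermediate
14 | 3,5-dihydroxy-4-{3,5-dihydroxy-4-[(3,4,5-trihydroxybenzoyl)oxy]benzoyloxy}benzoic acid (CNP0121783.0) | O=C(O)c1cc(O)c(OC(=O)c2cc(O)c(OC(=O)c3cc(O)c(O)c(O)c3)c(O)c2)c(O)c1 | target

Total step count: 8. Longest linear sequence: 7 steps (steps 2 to 8, from 3 to 14).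

Steps most likely to fail

1. Step 7 (oxygen insertion). The peracid may add too slowly to a carbonyl shielded by the two ortho benzyloxy groups of ring A. Ring B may migrate in part, or the benzyloxy-substituted rings may be hydroxylated before insertion occurs. The fallback forms the ring A O–C7 ester by acylation instead; it sets out from 8 and 6 and comes back at 13. Aldehyde 8 would be oxidised under Pinnick conditions (NaClO2, NaH2PO4, 2-methyl-2-butene, tBuOH/THF/H2O) to 3,5-bis(benzyloxy)-4-[3,4,5-tris(benzyloxy)benzoyloxy]benzoic acid F1. Acid 6 would be benzylated (BnBr, K2CO3, DMF) to benzyl 3,4,5-tris(benzyloxy)benzoate F2, and its central ether cleaved with MgBr2·OEt2 as in step 3 to give benzyl 3,5-bis(benzyloxy)-4-hydroxybenzoate F3. F1 would then be converted with (COCl)2 and cat. DMF into 3,5-bis(benzyloxy)-4-[3,4,5-tris(benzyloxy)benzoyloxy]benzoyl chloride F4. F4 would acylate the flanked phenol of F3 (Et3N, DMAP, CH2Cl2, rt to 40 °C) to give 13.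

2. Step 5 (aryl–carbonyl C–C bond). The isopropyl- or arylmagnesium chloride may attack the activated aryl ester of 8 and transfer the galloyl group instead of adding cleanly to the aldehyde. The fallback keeps that ester out of the organometallic step; it sets out from 5 (with 2 and 6) and comes back at 11. Phenol 5 would be silylated (tBuMe2SiCl, imidazole, DMF) to 3,5-bis(benzyloxy)-4-(tert-butyldimethylsilyloxy)benzaldehyde F5. Arylmagnesium chloride 9, made from 2 as in step 5, would add to F5 to give racemic benzyl 3,5-bis(benzyloxy)-4-{[3,5-bis(benzyloxy)-4-(tert-butyldimethylsilyloxy)phenyl](hydroxy)methyl}benzoate F6. Dess–Martin oxidation would give benzyl 3,5-bis(benzyloxy)-4-[3,5-bis(benzyloxy)-4-(tert-butyldimethylsilyloxy)benzoyl]benzoate F7. Desilylation (Bu4NF, AcOH, THF, 0 °C) would give benzyl 3,5-bis(benzyloxy)-4-[3,5-bis(benzyloxy)-4-hydroxybenzoyl]benzoate F8. Acylation of F8 with acid chloride 7, made from 6 as in step 4 (Et3N, DMAP, CH2Cl2), would give 11.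

3. Step 3 (regioselective debenzylation). Regiocontrol may be lost, with cleavage of a C3 or C5 benzyl ether or of two ethers, or conversion may stall. The fallback differentiates O4 by its acidity before any benzyl group is introduced; it sets out from 3 and comes back at 5. Aldehyde 3 would be mono-alkylated at the most acidic, para hydroxyl (allyl bromide 1.0 equiv, NaHCO3, DMF, rt) to give 4-(allyloxy)-3,5-dihydroxybenzaldehyde F9. Benzylation (BnBr, K2CO3, DMF) would give 4-(allyloxy)-3,5-bis(benzyloxy)benzaldehyde F10. Allyl transfer (cat. Pd(PPh3)4, K2CO3, MeOH, rt) would then release 5.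

Further compounds
F1 | step 7 | 3,5-bis(benzyloxy)-4-[3,4,5-tris(benzyloxy)benzoyloxy]benzoic acid | O=C(O)c1cc(OCc2ccccc2)c(OC(=O)c2cc(OCc3ccccc3)c(OCc3ccccc3)c(OCc3ccccc3)c2)c(OCc2ccccc2)c1
F2 | step 7 | benzyl 3,4,5-tris(benzyloxy)benzoate | O=C(OCc1ccccc1)c1cc(OCc2ccccc2)c(OCc2ccccc2)c(OCc2ccccc2)c1
F3 | step 7 | benzyl 3,5-bis(benzyloxy)-4-hydroxybenzoate | O=C(OCc1ccccc1)c1cc(OCc2ccccc2)c(O)c(OCc2ccccc2)c1
F4 | step 7 | 3,5-bis(benzyloxy)-4-[3,4,5-tris(benzyloxy)benzoyloxy]benzoyl chloride | O=C(Cl)c1cc(OCc2ccccc2)c(OC(=O)c2cc(OCc3ccccc3)c(OCc3ccccc3)c(OCc3ccccc3)c2)c(OCc2ccccc2)c1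
F5 | step 5 | 3,5-bis(benzyloxy)-4-(tert-butyldimethylsilyloxy)benzaldehyde | O=Cc1cc(OCc2ccccc2)c(O[Si](C)(C)C(C)(C)C)c(OCc2ccccc2)c1
F6 | step 5 | benzyl 3,5-bis(benzyloxy)-4-{[3,5-bis(benzyloxy)-4-(tert-butyldimethylsilyloxy)phenyl](hydroxy)methyl}benzoate, racemic | O=C(OCc1ccccc1)c1cc(OCc2ccccc2)c(C(O)c2cc(OCc3ccccc3)c(O[Si](C)(C)C(C)(C)C)c(OCc3ccccc3)c2)c(OCc2ccccc2)c1
F7 | step 5 | benzyl 3,5-bis(benzyloxy)-4-[3,5-bis(benzyloxy)-4-(tert-butyldimethylsilyloxy)benzoyl]benzoate | O=C(OCc1ccccc1)c1cc(OCc2ccccc2)c(C(=O)c2cc(OCc3ccccc3)c(O[Si](C)(C)C(C)(C)C)c(OCc3ccccc3)c2)c(OCc2ccccc2)c1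
F8 | step 5 | benzyl 3,5-bis(benzyloxy)-4-[3,5-bis(benzyloxy)-4-hydroxybenzoyl]benzoate | O=C(OCc1ccccc1)c1cc(OCc2ccccc2)c(C(=O)c2cc(OCc3ccccc3)c(O)c(OCc3ccccc3)c2)c(OCc2ccccc2)c1
F9 | step 3 | 4-(allyloxy)-3,5-dihydroxybenzaldehyde | O=Cc1cc(O)c(OCC=C)c(O)c1
F10 | step 3 | 4-(allyloxy)-3,5-bis(benzyloxy)benzaldehyde | O=Cc1cc(OCc2ccccc2)c(OCC=C)c(OCc2ccccc2)c1
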